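Monday's flask was charged with 5.6 equiv of partner, and substrate, the limiting reagent there, takes up one partner on its way to the intermediate, so at least 82.1% of that charge was a leftover. Going from Sunday's charge of 2.7 equiv to Monday's raised target at 4.0 min from 43% to 46%, a gain of 3 percentage points on readings that scatter by 2 points. The next run has to choose its partner charge from these flasks:

| setting | Thursday's | Sunday's | Monday's | amber | teal | violet |
|---|---|---|---|---|---|---|
| substrate | 15 mM | 15 mM | 15 mM | 15 mM | 15 mM | 15 mM |
| partner | 0.86 equiv | 2.7 equiv | 5.6 equiv | 6.20 equiv | 1.00 equiv | 2.50 equiv |
| remark | run made earlier | run made earlier | run made earlier |  |  |  |
| time |  |  |  | 4.0 min | 4.0 min | 4.0 min |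

- Thursday's (time / min: target / %): 0.333: 3; 0.667: 8; 1.00: 6; 2.00: 19; 4.00: 28
- Sunday's (time / min: target / %): 0.833: 11; 1.50: 21; 2.50: 34; 3.00: 34; 4.00: 43
- Monday's (time / min: target / %): 0.333: 5; 1.00: 22; 2.00: 34; 3.00: 42; 4.00: 46

(readings scatter by 2 percentage points)

- for by-product the crystals are counted in
- as a solid, counted per litre of solution: crystals
- candidate steps: crystals <-> by-product; substrate + partner -> intermediate + by-product; intermediate -> target; intermediate -> side product B; substrate + by-product -> side product A

- which of the two there is more of at the end, amber (side product A / target)
- which of the two there is more of at the end, teal (side product A / target)
- which of the two there is more of at the end, violet (side product A / target)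
- amount of target at the end, in percent of the substrate charged, amber
- amount of target at the end, in percent of the substrate charged, teal
- amount of target at the end, in percent of the substrate charged, violet

The reckoning here replaces each curve by one number. Substrate has two ways out, with partner or with by-product, and the share taking the partner way is set equal to the charge divided by the charge plus a constant. Thursday's and Monday's readings give that constant as 0.739 equiv and a ceiling of 52.1%, both with the scatter of those readings. The constant is the saturation charge, the partner charge at which the rule puts target at 4.0 min at half its ceiling, an apparent Michaelis constant counted in equivalents. For Sunday's flask, which was not used, the rule gives 40.9% against the 43% read.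

The rule then puts target in teal at 29.9%, in violet at 40.2% and in amber at 46.5%. If the share lost from the partner way ends as side product A, the estimate for teal is 42.5% of the substrate charged as side product A, more than its target, and the estimate for violet is 22.8%, less than its target. So teal's charge is dropped, and on this reckoning amber's adds 6.3 points over violet's while leaving at least 83.9% of its partner unused.

The forecast gives target 47% (43% to 51%) in amber, 31% (27% to 35%) in teal and 42% (38% to 46%) in violet. It names target as the larger in teal, saying of side product A at low partner, “even there I doubt it overtakes target”. There the reckoning here parts from it.

Target ends at 45.3% in amber, 29.5% in teal and 38.7% in violet, and in teal side product A stands at 38.9%, more than target.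

    crystals ⇌ by-product, rate k1*(cs1 - [by-product]) while solid is left; crystals form when [by-product] > cs1 (solubility = 15.0 mM, k = 0.350 /s)
    substrate + partner → intermediate + by-product (k = 1.10 /M/s)
    intermediate → target (k = 0.00640 /s)
    intermediate → side product B (k = 0.00480 /s)
    substrate + by-product → side product A (k = 2.70 /M/s)

One more flask, like violet but charged with 0.620 equiv of partner, gets from the saturation charge of 0.739 equiv a target of 23.8% and a lost share of 54.4%. That flask ends with target 22.9%, side product A 39.2% and substrate 12.9%.

(All runs are calculated with made-up constants, noise included.)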